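(Its constants are assumed; the flask was simulated.)

The amounts come first: alder, cedar and ash were charged alike with 0.50 M of substrate and differ in the time of reading.

    crystals ⇌ ring, rate k1*(cs1 - [ring]) while solid is left; crystals form when [ring] > cs1 (cs1 = 36 mM, k1 = 4.1 /h)
    2 substrate → open dimer (k2 = 0.0016 /M/h)
    substrate + open dimer → open trimer (k3 = 0.045 /M/h)
    substrate ⇌ ring (K4 = 20, k4 = 0.022 /h)

| flask | substrate | time |
|---|---|---|
| alder | 0.50 M | 10 h |
| cedar | 0.50 M | 20 h |
| ash | 0.50 M | 40 h |

- a species is counted by the substrate in it: one open dimer counts as two
- a species is counted by the substrate in it: one open trimer counts as three
- amounts and yields of ring count crystals too
- two of one species on the left: rate k times its square, two consumed each time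
- given per volume of solution although it is solid: crystals
- run time (alder): 10 h

- which of these there is most of at the end, counted by the substrate in it, alder (open dimer / open trimer / substrate / ring)
- which of these there is most of at the end, counted by the substrate in it, cedar (open dimer / open trimer / substrate / ring)
- which of these there is most of at the end, counted by the substrate in it, ash (open dimer / open trimer / substrate / ring)
- amount of the one of these that there is most of at the end, in percent of the substrate charged, alder
- amount of the one of these that there is most of at the end, in percent of the substrate charged, cedar
- amount of the one of these that there is most of at the end, in percent of the substrate charged, ash

I turned each constant into a time at that charge. By the forward rate of the ring step alone, substrate had a half-life of 32 h, and I first took plain first-order decay at that rate, which left 41.5% of the substrate in ash. My objection was the way back, since that step has an equilibrium constant of 20. But I reckoned that dissolved ring would reach its solubility of 36 mM after roughly 3.27 h, and that crystals, with a time of 0.244 h, would then need a surplus of 2.68 mM to take up the stream of ring at the charged amount of substrate. With dissolved ring near that solubility, the back rate came to 0.360% of the forward rate at the charged amount, and I dropped it.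

My second objection was open dimer. Substrate went forward into ring 14 times as fast as into open dimer at the start, which is a small drain but one I could count: held at the charge, it adds 0.00160 /h to the constant of 0.022 /h. That gave my carried quantity, the working half-life of substrate, a pseudo-first-order half-life made from the ring step and the dimer step together at the charged amount: 29.4 h. From those two rates at the charged amount I took ring's share of what substrate loses to be 93.2%.

Open trimer remained a doubt, for its constant is larger than that of the dimer step. Yet that step needs open dimer, and the time of an open dimer against substrate at the charge, 44.4 h, is longer than the reading of ash, so I left it out of the estimate.

I committed to substrate at 79.0% in alder and 62.4% in cedar, with ring at 35.1% in cedar, and to ring ahead in ash at 57.0% against substrate at 38.9%. The forecast named substrate at 78.7% for alder, which is below my figure there, substrate at 62.4% for cedar and ring at 57% for ash, and held that “Oligomerisation is a minor drain of only a few percent of the charge”.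

The flasks gave substrate at 79.1% in alder, substrate at 62.8% in cedar and ring at 57.0% in ash. Crystals in ash stood at 49.6% of the charge after 40.0 h. Read back from the 39.7% of substrate in ash, the half-life comes to 30.0 h, beside the 29.4 h I carried. For the same flask as alder read at 6.0 h, that 29.4 h gives substrate at 86.8% and ring at 12.3%, and that flask held 86.9% of substrate and, crystals counted, 12.3% of ring.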